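**Retrosynthetic overview**
- The target is a (2R,3R)-dihydroflavonol. Its ring A (C4a, C5, C6, C7, C8, C8a) carries OMe at C5, geranyl at C6, free OH at C7 and H at C8 beside the C4 acyl carbon: an acylphloroglucinol that reads as a folded tetracarbonyl chain whose C5 oxygen is already an enol methyl ether. The strategy rests on this feature.
- Last disconnection: the 4'-O-MOM ether. Key disconnection: C7–C8, a Dieckmann closure in which the C6 methyl group of a 2,3-dihydro-4H-pyran-4-one (ring C, future C8) attacks the ester of a beta-methoxyacrylate side chain on its C5 (future C5, C6, C7).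
- The side chain comes from C5 acylation of the 5-iodopyranone (I/Mg exchange, zinc, Negishi acylation) with methyl geranylmalonyl chloride, then enol O-methylation.
- Ring C comes from an asymmetric hetero-Diels–Alder reaction of 4-(methoxymethoxy)benzaldehyde with a methyl-substituted Danishefsky-type diene (sets C2), then trans-selective enolate hydroxylation (sets C3).
- Order of ring formation: ring B is bought, ring C is made in step 3, ring A is closed in step 13.

Key step: step 13

Remark: the methyl enol ether of acetylacetone is taken as a purchased material; "geranyl" means (2E)-3,7-dimethylocta-2,6-dien-1-yl; the malonyl carbon of the side chain is carried as a racemic or epimeric mixture until it becomes trigonal in step 11; the sense of induction in step 3 is assigned by analogy with BINOL–titanium additions to aromatic aldehydes and is to be confirmed on the first batch, with (R)-BINOL used instead if the antipode forms.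

**Route**

Step 1
Reactants: 1 4-hydroxybenzaldehyde
Product: 2 4-(methoxymethoxy)benzaldehyde
Conditions: MOMCl, iPr2NEt, CH2Cl2, 0 °C to rt
Reagents that add atoms: chloromethyl methyl ether, COCCl
Why: Base-mediated O-alkylation of the phenol (Williamson-type acetal formation) should give a MOM ether that withstands the bases, organometallics and fluoride used later and leaves with dilute acid at the end.

Step 2
Reactants: 3 (3E)-4-methoxypent-3-en-2-one
Product: 5 (3E)-4-methoxy-2-(trimethylsilyloxy)penta-1,3-diene, via lithium dienolate 4 (not isolated)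
Conditions: LiN(iPr)2, THF, −78 °C; then Me3SiCl, −78 °C to 0 °C; distillation
Reagents that add atoms: chlorotrimethylsilane, C[Si](C)(C)Cl
Why: Kinetic alpha-prime deprotonation of the vinylogous ester at the acetyl methyl group and O-silylation (silyl enol ether formation) should give the 1-alkoxy-3-siloxy diene of the Danishefsky type, whose extra methyl group becomes the C6 methyl group of the pyranone.

Step 3
Reactants: 2 4-(methoxymethoxy)benzaldehyde; 5 (3E)-4-methoxy-2-(trimethylsilyloxy)penta-1,3-diene
Product: 7 (2S)-2-[4-(methoxymethoxy)phenyl]-6-methyl-2,3-dihydro-4H-pyran-4-one, via silyl aldol adduct 6 (not isolated)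
Conditions: Ti(OiPr)4 (10 mol %), (S)-BINOL (20 mol %), 4 Å molecular sieves, toluene, −20 °C to 0 °C; then TFA (0.2 equiv), CH2Cl2, 0 °C
Reagents that add atoms: none
Why: Enantioselective hetero-Diels–Alder reaction running through a BINOL–titanium-catalysed Mukaiyama aldol addition and acid-promoted ring closure with loss of methanol, in which the chiral titanate should shield the Re face of the aldehyde so that the diene terminus adds to the Si face and sets C2 as S (the spatial arrangement of C2 in the target).

Step 4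
Reactants: 7 (2S)-2-[4-(methoxymethoxy)phenyl]-6-methyl-2,3-dihydro-4H-pyran-4-one
Product: 9 (2R,3R)-3-hydroxy-2-[4-(methoxymethoxy)phenyl]-6-methyl-2,3-dihydro-4H-pyran-4-one, via lithium enolate 8 (not isolated)
Conditions: LiN(iPr)2, THF, −78 °C; then 2-(phenylsulfonyl)-3-phenyloxaziridine, −78 °C; AcOH
Reagents that add atoms: 2-(phenylsulfonyl)-3-phenyloxaziridine (Davis oxaziridine), O=S(=O)(N1OC1c1ccccc1)c1ccccc1
Why: Davis hydroxylation of the kinetic alpha-prime enolate should deliver oxygen to the enolate face anti to the C2 aryl group, setting C3 trans to C2 (3R), which is also the diequatorial and thermodynamically preferred arrangement.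

Step 5
Reactants: 9 (2R,3R)-3-hydroxy-2-[4-(methoxymethoxy)phenyl]-6-methyl-2,3-dihydro-4H-pyran-4-one
Product: 10 (2R,3R)-3-(tert-butyldimethylsilyloxy)-2-[4-(methoxymethoxy)phenyl]-6-methyl-2,3-dihydro-4H-pyran-4-one
Conditions: tBuMe2SiOTf, 2,6-lutidine, CH2Cl2, −78 °C to 0 °C
Reagents that add atoms: tert-butyldimethylsilyl triflate, CC(C)(C)[Si](C)(C)OS(=O)(=O)C(F)(F)F
Why: Silyl ether formation on the secondary alpha-hydroxy ketone with a hindered pyridine base removes the acidic O–H before the organometallic and alkylation steps without touching either stereocentre.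

Step 6
Reactants: 10 (2R,3R)-3-(tert-butyldimethylsilyloxy)-2-[4-(methoxymethoxy)phenyl]-6-methyl-2,3-dihydro-4H-pyran-4-one
Product: 11 (2R,3R)-3-(tert-butyldimethylsilyloxy)-5-iodo-2-[4-(methoxymethoxy)phenyl]-6-methyl-2,3-dihydro-4H-pyran-4-one
Conditions: I2, pyridine, CH2Cl2, 0 °C to rt, dark
Reagents that add atoms: iodine, II
Why: Electrophilic alpha-iodination of the enone with iodine–pyridine should take place at C5, the nucleophilic carbon of the ring enol ether, and gives the alkenyl iodide needed for metalation.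

Step 7
Reactants: 12 dimethyl malonate; 13 geranyl bromide
Product: 14 dimethyl 2-geranylmalonate
Conditions: K2CO3, acetone, reflux (12 in twofold excess)
Reagents that add atoms: none
Why: Malonic ester alkylation by SN2 displacement at the primary allylic bromide keeps the E geometry of the geranyl unit, and the excess of malonate suppresses dialkylation.

Step 8
Reactants: 14 dimethyl 2-geranylmalonate
Product: 15 2-geranyl-3-methoxy-3-oxopropanoic acid (racemic)
Conditions: KOH (1.0 equiv), MeOH/THF, 0 °C to rt; then cold dilute HCl to pH 2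
Reagents that add atoms: potassium hydroxide, [K+].[OH-]
Why: Mono-saponification of a malonic diester with one equivalent of hydroxide stops at the half ester because the carboxylate formed deactivates the second ester group.

Step 9
Reactants: 15 2-geranyl-3-methoxy-3-oxopropanoic acid
Product: 16 methyl 3-chloro-2-geranyl-3-oxopropanoate (racemic, used crude)
Conditions: 1-chloro-N,N,2-trimethylprop-1-en-1-amine, CH2Cl2, 0 °C to rt
Reagents that add atoms: 1-chloro-N,N,2-trimethylprop-1-en-1-amine (Ghosez reagent), CC(C)=C(Cl)N(C)C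
Why: Acid chloride formation with the alpha-chloroenamine proceeds under neutral conditions and releases no HCl, which protects the trisubstituted alkenes of the geranyl chain from hydrochlorination.

Step 10
Reactants: 11 (2R,3R)-3-(tert-butyldimethylsilyloxy)-5-iodo-2-[4-(methoxymethoxy)phenyl]-6-methyl-2,3-dihydro-4H-pyran-4-one; 16 methyl 3-chloro-2-geranyl-3-oxopropanoate
Product: 19 methyl 2-geranyl-3-oxo-3-[(2R,3R)-3-(tert-butyldimethylsilyloxy)-2-[4-(methoxymethoxy)phenyl]-6-methyl-4-oxo-3,4-dihydro-2H-pyran-5-yl]propanoate (epimers at C2 of the propanoate), via alkenylmagnesium chloride 17 (not isolated), via alkenylzinc chloride 18 (not isolated)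
Conditions: iPrMgCl·LiCl, THF, −78 °C; ZnCl2, −78 °C to −30 °C; then 16, Pd(PPh3)4 (5 mol %), −30 °C to rt
Reagents that add atoms: none
Why: Iodine–magnesium exchange at the activated alkenyl iodide, transmetalation to zinc and Negishi acylation with the acid chloride should form the C5–acyl bond, since the exchange outruns carbonyl addition at −78 °C and the weakly basic alkenylzinc spares the ring ketone, the silyl ether and the acidic C–H of the malonyl unit.

Step 11
Reactants: 19 methyl 2-geranyl-3-oxo-3-[(2R,3R)-3-(tert-butyldimethylsilyloxy)-2-[4-(methoxymethoxy)phenyl]-6-methyl-4-oxo-3,4-dihydro-2H-pyran-5-yl]propanoate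
Product: 21 methyl (2E)-2-geranyl-3-methoxy-3-[(2R,3R)-3-(tert-butyldimethylsilyloxy)-2-[4-(methoxymethoxy)phenyl]-6-methyl-4-oxo-3,4-dihydro-2H-pyran-5-yl]prop-2-enoate, via potassium enolate 20 (not isolated)
Conditions: KN(SiMe3)2 (1.05 equiv), 18-crown-6, THF, −78 °C; then MeOTf, −78 °C to −40 °C
Reagents that add atoms: methyl triflate, COS(=O)(=O)C(F)(F)F
Why: O-alkylation of a beta-keto ester enolate, in which the crown-separated potassium enolate and the hard electrophile should react at the ketone oxygen because C-methylation would build a quaternary centre beside the bulky pyranone, while the E or Z outcome is not critical because both isomers converge in step 13.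

Step 12
Reactants: 21 methyl (2E)-2-geranyl-3-methoxy-3-[(2R,3R)-3-(tert-butyldimethylsilyloxy)-2-[4-(methoxymethoxy)phenyl]-6-methyl-4-oxo-3,4-dihydro-2H-pyran-5-yl]prop-2-enoate
Product: 22 methyl (2E)-2-geranyl-3-[(2R,3R)-3-hydroxy-2-[4-(methoxymethoxy)phenyl]-6-methyl-4-oxo-3,4-dihydro-2H-pyran-5-yl]-3-methoxyprop-2-enoate
Conditions: HF·pyridine, pyridine, THF, 0 °C to rt
Reagents that add atoms: none
Why: Fluoride-mediated silyl ether cleavage under buffered, non-basic conditions frees the C3 hydroxyl without epimerising C3 and without hydrolysing the MOM ether or the two enol ethers.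

Step 13
Reactants: 22 methyl (2E)-2-geranyl-3-[(2R,3R)-3-hydroxy-2-[4-(methoxymethoxy)phenyl]-6-methyl-4-oxo-3,4-dihydro-2H-pyran-5-yl]-3-methoxyprop-2-enoate
Product: 25 (2R,3R)-6-geranyl-3,7-dihydroxy-5-methoxy-2-[4-(methoxymethoxy)phenyl]chroman-4-one, via dilithium alkoxide-dienolate 23 (not isolated), via lithium dienone alkoxide 24 (not isolated)
Conditions: LiN(SiMe3)2 (3.5 equiv), THF, −78 °C to 0 °C, argon; AcOH, −78 °C
Reagents that add atoms: none
Why: The first equivalent of base makes the C3 lithium alkoxide, which blocks enolisation at C3, and the second removes a proton from the C6 methyl group of the pyranone (future C8) to give dienolate 23, whose charge also reaches the acrylate ester so that the enol-ether double bond can rotate and either geometric isomer can reach the reactive conformer with the ester cis to the pyranone. The methylene carbon of 23 attacks the ester carbonyl (future C7) in a 6-exo-trig Dieckmann (intramolecular Claisen) closure that forms the C7–C8 bond and ring A, methoxide leaves to give dienone 24, and the third equivalent of base removes a C8 proton so that the ring ends as the C7 phenoxide, which makes the sequence irreversible. The closest known reactions are the Claisen-type cyclisations of polyketo esters to acylphloroglucinols and the acylation of gamma-deprotonated 6-methylpyranones by esters. No stereocentre is formed, and C2 and C3 are retained because the alkoxide suppresses deprotonation at C3, C2 bears no acidic hydrogen and the protected 4'-oxygen cannot open ring C through a quinone methide. The selectivities needed are gamma- over alpha-prime deprotonation and C- over O-acylation of the dienolate, secured by the C3 alkoxide, by the doubly vinylogous acidity of the methyl group and by aromatisation, which drains the C-acylation product while an enol lactone from O-attack can be reopened by methoxide. The C5 methoxy and C6 geranyl groups are carried in from the chain, so the 5-OMe/7-OH pattern needs no differentiation of phenols.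

Step 14
Reactants: 25 (2R,3R)-6-geranyl-3,7-dihydroxy-5-methoxy-2-[4-(methoxymethoxy)phenyl]chroman-4-one
Product: 26 (2R,3R)-6-geranyl-3,7-dihydroxy-2-(4-hydroxyphenyl)-5-methoxychroman-4-one (target)
Conditions: aqueous HCl (3 M), MeOH, rt to 40 °C
Reagents that add atoms: none
Why: Acid-catalysed acetal cleavage (MOM ether removal) in methanol frees the 4'-phenol under conditions in routine use for MOM-protected prenylated flavonoids, which should leave the geranyl chain, the C5 methyl ether and the trans-2,3 configuration untouched.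

**Compound list**
1 | 4-hydroxybenzaldehyde | O=Cc1ccc(O)cc1 | starting material
2 | 4-(methoxymethoxy)benzaldehyde | COCOc1ccc(C=O)cc1 | intermediate
3 | (3E)-4-methoxypent-3-en-2-one | CO/C(C)=C/C(C)=O | starting material
4 | lithium (3E)-4-methoxypenta-1,3-dien-2-olate | CO/C(C)=C/C(=C)[O-].[Li+] | intermediate (not isolated)
5 | (3E)-4-methoxy-2-(trimethylsilyloxy)penta-1,3-diene | CO/C(C)=C/C(=C)O[Si](C)(C)C | intermediate
6 | (1S,4E)-5-methoxy-1-[4-(methoxymethoxy)phenyl]-1-(trimethylsilyloxy)hex-4-en-3-one | CO/C(C)=C/C(=O)C[C@H](O[Si](C)(C)C)c1ccc(OCOC)cc1 | intermediate (not isolated)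
7 | (2S)-2-[4-(methoxymethoxy)phenyl]-6-methyl-2,3-dihydro-4H-pyran-4-one | CC1=CC(=O)C[C@@H](c2ccc(OCOC)cc2)O1 | intermediate
8 | lithium (2S)-2-[4-(methoxymethoxy)phenyl]-6-methyl-2H-pyran-4-olate | CC1=CC([O-])=C[C@@H](c2ccc(OCOC)cc2)O1.[Li+] | intermediate (not isolated)
9 | (2R,3R)-3-hydroxy-2-[4-(methoxymethoxy)phenyl]-6-methyl-2,3-dihydro-4H-pyran-4-one | CC1=CC(=O)[C@H](O)[C@@H](c2ccc(OCOC)cc2)O1 | intermediate
10 | (2R,3R)-3-(tert-butyldimethylsilyloxy)-2-[4-(methoxymethoxy)phenyl]-6-methyl-2,3-dihydro-4H-pyran-4-one | CC1=CC(=O)[C@H](O[Si](C)(C)C(C)(C)C)[C@@H](c2ccc(OCOC)cc2)O1 | intermediate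
11 | (2R,3R)-3-(tert-butyldimethylsilyloxy)-5-iodo-2-[4-(methoxymethoxy)phenyl]-6-methyl-2,3-dihydro-4H-pyran-4-one | CC1=C(I)C(=O)[C@H](O[Si](C)(C)C(C)(C)C)[C@@H](c2ccc(OCOC)cc2)O1 | intermediate
12 | dimethyl malonate | COC(=O)CC(=O)OC | starting material
13 | geranyl bromide, (2E)-1-bromo-3,7-dimethylocta-2,6-diene | BrC/C=C(\C)CCC=C(C)C | starting material
14 | dimethyl 2-geranylmalonate | COC(=O)C(C/C=C(\C)CCC=C(C)C)C(=O)OC | intermediate
15 | 2-geranyl-3-methoxy-3-oxopropanoic acid (racemic) | COC(=O)C(C/C=C(\C)CCC=C(C)C)C(=O)O | intermediate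
16 | methyl 3-chloro-2-geranyl-3-oxopropanoate (racemic) | COC(=O)C(C/C=C(\C)CCC=C(C)C)C(Cl)=O | intermediate
17 | [(2R,3R)-3-(tert-butyldimethylsilyloxy)-2-[4-(methoxymethoxy)phenyl]-6-methyl-4-oxo-3,4-dihydro-2H-pyran-5-yl]magnesium chloride (LiCl complex) | CC1=C([Mg]Cl)C(=O)[C@H](O[Si](C)(C)C(C)(C)C)[C@@H](c2ccc(OCOC)cc2)O1 | intermediate (not isolated)
18 | [(2R,3R)-3-(tert-butyldimethylsilyloxy)-2-[4-(methoxymethoxy)phenyl]-6-methyl-4-oxo-3,4-dihydro-2H-pyran-5-yl]zinc chloride | CC1=C([Zn]Cl)C(=O)[C@H](O[Si](C)(C)C(C)(C)C)[C@@H](c2ccc(OCOC)cc2)O1 | intermediate (not isolated)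
19 | methyl 2-geranyl-3-oxo-3-[(2R,3R)-3-(tert-butyldimethylsilyloxy)-2-[4-(methoxymethoxy)phenyl]-6-methyl-4-oxo-3,4-dihydro-2H-pyran-5-yl]propanoate | COC(=O)C(C/C=C(\C)CCC=C(C)C)C(=O)C1=C(C)O[C@H](c2ccc(OCOC)cc2)[C@@H](O[Si](C)(C)C(C)(C)C)C1=O | intermediate
20 | potassium enolate of 19 (enolate oxygen on the side-chain ketone carbon) | COC(=O)C(C/C=C(\C)CCC=C(C)C)=C([O-])C1=C(C)O[C@H](c2ccc(OCOC)cc2)[C@@H](O[Si](C)(C)C(C)(C)C)C1=O.[K+] | intermediate (not isolated)
21 | methyl (2E)-2-geranyl-3-methoxy-3-[(2R,3R)-3-(tert-butyldimethylsilyloxy)-2-[4-(methoxymethoxy)phenyl]-6-methyl-4-oxo-3,4-dihydro-2H-pyran-5-yl]prop-2-enoate | COC(=O)/C(C/C=C(\C)CCC=C(C)C)=C(/OC)C1=C(C)O[C@H](c2ccc(OCOC)cc2)[C@@H](O[Si](C)(C)C(C)(C)C)C1=O | intermediate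
22 | methyl (2E)-2-geranyl-3-[(2R,3R)-3-hydroxy-2-[4-(methoxymethoxy)phenyl]-6-methyl-4-oxo-3,4-dihydro-2H-pyran-5-yl]-3-methoxyprop-2-enoate | COC(=O)/C(C/C=C(\C)CCC=C(C)C)=C(/OC)C1=C(C)O[C@H](c2ccc(OCOC)cc2)[C@@H](O)C1=O | intermediate (key-step precursor)
23 | dilithium salt of 22: C3 alkoxide and C4 dienolate with exocyclic methylene at C6 of the pyran | COC(=O)/C(C/C=C(\C)CCC=C(C)C)=C(/OC)C1=C([O-])[C@H]([O-])[C@@H](c2ccc(OCOC)cc2)OC1=C.[Li+].[Li+] | intermediate (not isolated)
24 | lithium (2R,3R)-6-geranyl-5-methoxy-2-[4-(methoxymethoxy)phenyl]-4,7-dioxo-2,3,7,8-tetrahydro-4H-chromen-3-olate | COC1=C(C/C=C(\C)CCC=C(C)C)C(=O)CC2=C1C(=O)[C@H]([O-])[C@@H](c1ccc(OCOC)cc1)O2.[Li+] | intermediate (not isolated)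
25 | (2R,3R)-6-geranyl-3,7-dihydroxy-5-methoxy-2-[4-(methoxymethoxy)phenyl]chroman-4-one | COc1c(C/C=C(\C)CCC=C(C)C)c(O)cc2c1C(=O)[C@H](O)[C@@H](c1ccc(OCOC)cc1)O2 | intermediate (key-step product)
26 | (2R,3R)-6-geranyl-3,7-dihydroxy-2-(4-hydroxyphenyl)-5-methoxychroman-4-one | COc1c(C/C=C(\C)CCC=C(C)C)c(O)cc2c1C(=O)[C@H](O)[C@@H](c1ccc(O)cc1)O2 | target

**Step count**
Total: 14 steps. Longest linear sequence: 10 steps (steps 1, 3, 4, 5, 6, 10, 11, 12, 13, 14) from 4-hydroxybenzaldehyde.

**Steps most likely to fail**

Step 13. The dianion may be deprotonated at C3 as well, which would open ring C by loss of the ring oxygen or epimerise C3. The methylene carbanion may also attack the electron-rich, twisted acrylate ester too slowly, so that intermolecular condensation takes over. The fallback gives up the pre-formed enol ether and uses the classical Claisen-type cyclisation of the unmasked polyketo ester, followed by differentiation of the two phenols; it also covers a failure of the enol O-methylation in step 11. It sets out from 19: excess LiN(SiMe3)2 in THF (or Mg(OMe)2 in MeOH) should close ring A to (2R,3R)-3-(tert-butyldimethylsilyloxy)-6-geranyl-5,7-dihydroxy-2-[4-(methoxymethoxy)phenyl]chroman-4-one F1. The C7 hydroxyl, which is not hydrogen-bonded, is then protected with MOMCl and iPr2NEt to give (2R,3R)-3-(tert-butyldimethylsilyloxy)-6-geranyl-5-hydroxy-7-(methoxymethoxy)-2-[4-(methoxymethoxy)phenyl]chroman-4-one F2. The chelated C5 hydroxyl is methylated with MeI and Ag2O to give (2R,3R)-3-(tert-butyldimethylsilyloxy)-6-geranyl-5-methoxy-7-(methoxymethoxy)-2-[4-(methoxymethoxy)phenyl]chroman-4-one F3. HF·pyridine then gives (2R,3R)-6-geranyl-3-hydroxy-5-methoxy-7-(methoxymethoxy)-2-[4-(methoxymethoxy)phenyl]chroman-4-one F4, and aqueous HCl in MeOH removes both MOM ethers, so that the fallback comes back to the route at 26.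

Step 10. The exchange may be incomplete, the Grignard reagent may add to the ring carbonyl, or the alkenylmetal may be protonated by the acidic C–H of the acid chloride (ketene formation), which returns the de-iodinated pyranone. The fallback replaces the polar organometallic by a neutral tin route. It sets out from 11: Me3SnSnMe3 with Pd(PPh3)4 in toluene at 90 °C should give (2R,3R)-3-(tert-butyldimethylsilyloxy)-2-[4-(methoxymethoxy)phenyl]-6-methyl-5-(trimethylstannyl)-2,3-dihydro-4H-pyran-4-one F5. Stille acylation of this stannane with acid chloride 16 (Pd2(dba)3, AsPh3, THF, 50 °C) comes back to the route at 19.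

Step 4. The base may deprotonate the C6 methyl group instead of C3, so that oxygen enters at the wrong carbon; the enolate may add to the sulfonimine formed from the oxidant; or the facial selectivity may be poor. The fallback exchanges the enolate oxidation for the alpha-prime acetoxylation of enones with Mn(OAc)3, a reaction of the manganese enolate that is selective for the alpha-prime carbon and enters anti to the C2 substituent. It sets out from 7: Mn(OAc)3 in benzene at reflux should give (2R,3R)-2-[4-(methoxymethoxy)phenyl]-6-methyl-4-oxo-3,4-dihydro-2H-pyran-3-yl acetate F6. Brief methanolysis (K2CO3, MeOH, 0 °C) comes back to the route at 9.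

Further compounds
F1 | step 13 | (2R,3R)-3-(tert-butyldimethylsilyloxy)-6-geranyl-5,7-dihydroxy-2-[4-(methoxymethoxy)phenyl]chroman-4-one | Oc1c(C/C=C(\C)CCC=C(C)C)c(O)cc2c1C(=O)[C@H](O[Si](C)(C)C(C)(C)C)[C@@H](c1ccc(OCOC)cc1)O2
F2 | step 13 | (2R,3R)-3-(tert-butyldimethylsilyloxy)-6-geranyl-5-hydroxy-7-(methoxymethoxy)-2-[4-(methoxymethoxy)phenyl]chroman-4-one | Oc1c(C/C=C(\C)CCC=C(C)C)c(OCOC)cc2c1C(=O)[C@H](O[Si](C)(C)C(C)(C)C)[C@@H](c1ccc(OCOC)cc1)O2
F3 | step 13 | (2R,3R)-3-(tert-butyldimethylsilyloxy)-6-geranyl-5-methoxy-7-(methoxymethoxy)-2-[4-(methoxymethoxy)phenyl]chroman-4-one | COc1c(C/C=C(\C)CCC=C(C)C)c(OCOC)cc2c1C(=O)[C@H](O[Si](C)(C)C(C)(C)C)[C@@H](c1ccc(OCOC)cc1)O2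
F4 | step 13 | (2R,3R)-6-geranyl-3-hydroxy-5-methoxy-7-(methoxymethoxy)-2-[4-(methoxymethoxy)phenyl]chroman-4-one | COc1c(C/C=C(\C)CCC=C(C)C)c(OCOC)cc2c1C(=O)[C@H](O)[C@@H](c1ccc(OCOC)cc1)O2
F5 | step 10 | (2R,3R)-3-(tert-butyldimethylsilyloxy)-2-[4-(methoxymethoxy)phenyl]-6-methyl-5-(trimethylstannyl)-2,3-dihydro-4H-pyran-4-one | CC1=C([Sn](C)(C)C)C(=O)[C@H](O[Si](C)(C)C(C)(C)C)[C@@H](c2ccc(OCOC)cc2)O1
F6 | step 4 | (2R,3R)-2-[4-(methoxymethoxy)phenyl]-6-methyl-4-oxo-3,4-dihydro-2H-pyran-3-yl acetate | CC1=CC(=O)[C@H](OC(C)=O)[C@@H](c2ccc(OCOC)cc2)O1
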